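**Retrosynthetic overview**
- The target comes from one acid deprotection (acetonide, tert-butyl ether, tert-butyl ester). The C2–C1′ diene bond comes from a Suzuki coupling of a 2-iodocyclohexenone with an (R,E)-alkenylboronate.
- The cyclohexenone comes from a one-carbon ring expansion of a 2-iodocyclopentenone acetonide. A diazo carbon (C6) that already carries the whole acid chain is inserted into the C1–C5 bond by a 1,2-shift of C5, and this sets C6.
- The iodocyclopentenone comes from the commercial (4R,5R)-dihydroxycyclopentenone acetonide, which supplies C4 and C5, by β-(tert-butoxymethyl) substitution and α-iodination.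
- The diazoalkane comes from trimethylsilyldiazomethane and γ-bromotiglate (made from tiglic acid). The boronate comes from (R)-propylene oxide and butenyl Grignard, followed by cross-metathesis with vinyl-Bpin.
- Ring order: the only carbocycle is bought as a five-membered ring and enlarged to six in step 8. The dioxolane is present from the start and is opened in the last step.

Reading of the target: the ring is numbered C1 (C=O), C2 (alkenyl), C3 (CH2OH), C4 and C5 (carbinols), C6 (acid chain). The SMILES reads 4R,5S,6R, so 4-OH, 5-OH and the C6 chain are all cis. The heptenyl carbinol is 6′R and both chain alkenes are E. This numbering is also used for the five-membered precursors.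

**Step 1**
Reactants: 1 tiglic acid
Product: 2 tert-butyl (E)-2-methylbut-2-enoate
Conditions: isobutene (excess), H2SO4 (cat.), CH2Cl2, sealed flask, rt
Reagents that add atoms: isobutene CC(C)=C
Why: Acid-catalysed addition of the carboxylic acid to isobutene (tert-butyl cation capture) gives the acid-labile ester that falls off in step 10, and the E alkene is not touched.

**Step 2**
Reactants: 2 tert-butyl (E)-2-methylbut-2-enoate
Product: 3 tert-butyl (E)-4-bromo-2-methylbut-2-enoate
Conditions: NBS (1.05 equiv), AIBN (5 mol%), PhCF3, reflux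
Reagents that add atoms: N-bromosuccinimide O=C1CCC(=O)N1Br
Why: Wohl–Ziegler allylic bromination of a tiglate goes mainly at the terminal γ-CH3 with retention of the E geometry, and the minor 2-bromomethyl isomer is removed by chromatography.

**Step 3**
Reactants: 3 tert-butyl (E)-4-bromo-2-methylbut-2-enoate, 4 (trimethylsilyl)diazomethane
Product: 6 tert-butyl (E)-5-diazo-2-methyl-5-(trimethylsilyl)pent-2-enoate, via lithio(trimethylsilyl)diazomethane 5 (not isolated)
Conditions: 4, n-BuLi, THF, −78 °C; then 3, −78 → −40 °C; cold aqueous work-up, product stored ≤ −20 °C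
Reagents that add atoms: none
Why: C-alkylation of lithiated trimethylsilyldiazomethane (SN2 at the primary allylic bromide, faster at −78 °C than attack on the hindered α-methyl tert-butyl enoate) gives a silyl-stabilised diazoalkane that holds C6–C9 and the ester.

**Step 4**
Reactants: 7 (R)-propylene oxide, 8 but-3-enylmagnesium bromide
Product: 9 (R)-hept-6-en-2-ol
Conditions: CuI (10 mol%), THF, −30 → 0 °C; aq NH4Cl
Reagents that add atoms: none
Why: Copper-catalysed Grignard opening of the epoxide occurs by SN2 at the CH2 terminus, so the stereocentre of 7 is untouched and becomes C6′ (R).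

**Step 5**
Reactants: 9 (R)-hept-6-en-2-ol, 10 vinylboronic acid pinacol ester
Product: 11 (R,E)-7-(4,4,5,5-tetramethyl-1,3,2-dioxaborolan-2-yl)hept-6-en-2-ol
Conditions: Grubbs II (3 mol%), 10 (1.5 equiv), CH2Cl2, 40 °C
Reagents that add atoms: none
Why: Olefin cross-metathesis of a terminal alkene with vinyl-Bpin gives the E-alkenylboronate selectively and tolerates the free alcohol.

**Step 6**
Reactants: 12 (3aR,6aR)-2,2-dimethyl-3a,6a-dihydro-4H-cyclopenta[d][1,3]dioxol-4-one, 13 tert-butyl methyl ether
Product: 18 (3aR,6aR)-6-(tert-butoxymethyl)-2,2-dimethyl-3a,6a-dihydro-4H-cyclopenta[d][1,3]dioxol-4-one, via tert-butoxymethylpotassium 14 (not isolated), via tert-butoxymethyllithium 15 (not isolated), via lithium bis(tert-butoxymethyl)cuprate 16 (not isolated), via the lithium enolate of the 1,4-adduct 17 (not isolated)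
Conditions: 13, s-BuLi, KOtBu, −78 °C; LiBr, THF; CuBr·SMe2, −78 → −30 °C; 12, −78 °C; then PhS(Cl)=NtBu, −78 °C → rt; aq NH4Cl
Reagents that add atoms: none
Why: One-pot β-substitution of an enone, in which Gilman cuprate 16 adds 1,4 anti to the dioxolane and enolate 17 is dehydrogenated in situ (Mukaiyama dehydrogenation, sulfur attack at C2 then syn-elimination with C3–H), which restores the enone, erases the transient C3 centre and leaves C4 and C5 of 12 intact.

**Step 7**
Reactants: 18 the 3-(tert-butoxymethyl)cyclopentenone acetonide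
Product: 19 (3aR,6aR)-6-(tert-butoxymethyl)-5-iodo-2,2-dimethyl-3a,6a-dihydro-4H-cyclopenta[d][1,3]dioxol-4-one
Conditions: I2 (1.5 equiv), pyridine–CH2Cl2 (1:1), 0 °C → rt
Reagents that add atoms: iodine II
Why: Johnson-type α-iodination (reversible 1,4-addition of pyridine, iodination of the enolate, E1cB loss of pyridine) works on 3-alkoxymethyl-4,5-O-isopropylidene-cyclopentenones, and the buffered medium spares the acetal and the ether.

**Step 8**
Reactants: 19 the 2-iodocyclopentenone acetonide, 6 the C-silyl diazoalkane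
Product: 21 tert-butyl (E)-4-[(3aS,4R,7aR)-7-(tert-butoxymethyl)-6-iodo-2,2-dimethyl-5-oxo-3a,4,5,7a-tetrahydro-1,3-benzodioxol-4-yl]-2-methylbut-2-enoate, via tert-butyl (E)-5-diazo-2-methylpent-2-enoate 20 (not isolated)
Conditions: (a) 6 (1.2 equiv), K2CO3 (10 mol%), MeOH–toluene, −20 °C, cold water wash, dry; (b) solution added to 19, Sc(OTf)3 (10 mol%), toluene, −78 → −40 °C
Reagents that add atoms: none
Why: Proposed new method: a Lewis-acid-catalysed Tiffeneau–Demjanov-type carbon insertion in which the nucleophilic diazo carbon of 20 adds to the Sc(III)-bound C1=O of 19 from the convex face (anti to the dioxolane); in the least crowded staggered adduct C6–H lies over the ring, the CH2 arm points outwards next to the small C5–H and away from the in-plane iodine, and the slim N2+ sits between O–Sc and C2, that is antiperiplanar to C1–C5, so loss of N2 is concerted with the 1,2-shift of C5 (retention at C5, inversion at C6), which enlarges the ring and puts the chain cis to both C–O bonds (C6 = R), while the sp2, iodine-bearing C2 is a poor migrating group whose shift would also break the enone conjugation; the closest known reaction types are the Sc(OTf)3-catalysed homologation of simple cycloalkanones with substituted diazomethanes and the BF3-promoted diazoacetate enlargement of cycloalkenones (saturated α′ carbon migrates), neither of which has been shown for an α′-alkoxy-α-halocyclopentenone or for an ester-bearing alkyldiazomethane released from its C-silyl precursor.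

**Step 9**
Reactants: 21 the ring-enlarged iodo ketone, 11 the (R,E)-alkenylboronate
Product: 22 tert-butyl (E)-4-[(3aS,4R,7aR)-7-(tert-butoxymethyl)-6-[(1E,6R)-6-hydroxyhept-1-en-1-yl]-2,2-dimethyl-5-oxo-3a,4,5,7a-tetrahydro-1,3-benzodioxol-4-yl]-2-methylbut-2-enoate
Conditions: Pd(dppf)Cl2 (5 mol%), Ph3As (10 mol%), Cs2CO3 (1.5 equiv), DMF–THF–H2O, rt, 1–2 h
Reagents that add atoms: none
Why: Suzuki–Miyaura coupling in which the 2-iodoenone undergoes oxidative addition at rt, the E geometry of 11 is retained, and the short contact with a weak aqueous base is of the kind that epimerisable β-oxy ketones survive, so C6 and the C5–O bond are kept.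

**Step 10**
Reactants: 22 the fully protected precursor
Product: 23 pestallic acid I, (E)-4-[(1R,5R,6S)-5,6-dihydroxy-4-(hydroxymethyl)-3-[(1E,6R)-6-hydroxyhept-1-en-1-yl]-2-oxocyclohex-3-en-1-yl]-2-methylbut-2-enoic acid
Conditions: TFA–H2O (9:1), 0 °C → rt; evaporation with toluene
Reagents that add atoms: none
Why: Global acidolysis (loss of tert-butyl cation from the ester and the ether, plus acetal hydrolysis) frees all groups in one operation without base, so no E1cB, retro-aldol or C6 epimerisation pathway is opened and no stereocentre is touched.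

**Compound list**
1 | tiglic acid | C/C=C(\C)C(=O)O | starting material
2 | tert-butyl (E)-2-methylbut-2-enoate | C/C=C(\C)C(=O)OC(C)(C)C | intermediate
3 | tert-butyl (E)-4-bromo-2-methylbut-2-enoate | C/C(=C\CBr)C(=O)OC(C)(C)C | intermediate
4 | (trimethylsilyl)diazomethane | C[Si](C)(C)C=[N+]=[N-] | starting material
5 | lithio(trimethylsilyl)diazomethane | [Li]C(=[N+]=[N-])[Si](C)(C)C | intermediate
6 | tert-butyl (E)-5-diazo-2-methyl-5-(trimethylsilyl)pent-2-enoate | C/C(=C\CC(=[N+]=[N-])[Si](C)(C)C)C(=O)OC(C)(C)C | intermediate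
7 | (R)-propylene oxide | C[C@@H]1CO1 | starting material
8 | but-3-enylmagnesium bromide | C=CCC[Mg]Br | starting material
9 | (R)-hept-6-en-2-ol | C=CCCC[C@@H](C)O | intermediate
10 | vinylboronic acid pinacol ester | C=CB1OC(C)(C)C(C)(C)O1 | starting material
11 | (R,E)-7-(4,4,5,5-tetramethyl-1,3,2-dioxaborolan-2-yl)hept-6-en-2-ol | C[C@@H](O)CCC/C=C/B1OC(C)(C)C(C)(C)O1 | intermediate
12 | (3aR,6aR)-2,2-dimethyl-3a,6a-dihydro-4H-cyclopenta[d][1,3]dioxol-4-one (acetonide of (4R,5R)-4,5-dihydroxycyclopent-2-enone) | O=C1C=C[C@H]2OC(C)(C)O[C@@H]12 | starting material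
13 | tert-butyl methyl ether | COC(C)(C)C | starting material
14 | tert-butoxymethylpotassium | [K]COC(C)(C)C | intermediate
15 | tert-butoxymethyllithium | [Li]COC(C)(C)C | intermediate
16 | lithium bis(tert-butoxymethyl)cuprate | [Li+].CC(C)(C)OC[Cu-]COC(C)(C)C | intermediate
17 | lithium enolate of the 1,4-adduct (CH2OtBu trans to the dioxolane) | [Li]OC1=C[C@H](COC(C)(C)C)[C@H]2OC(C)(C)O[C@@H]12 | intermediate
18 | (3aR,6aR)-6-(tert-butoxymethyl)-2,2-dimethyl-3a,6a-dihydro-4H-cyclopenta[d][1,3]dioxol-4-one | O=C1C=C(COC(C)(C)C)[C@H]2OC(C)(C)O[C@@H]12 | intermediate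
19 | (3aR,6aR)-6-(tert-butoxymethyl)-5-iodo-2,2-dimethyl-3a,6a-dihydro-4H-cyclopenta[d][1,3]dioxol-4-one | O=C1C(I)=C(COC(C)(C)C)[C@H]2OC(C)(C)O[C@@H]12 | intermediate
20 | tert-butyl (E)-5-diazo-2-methylpent-2-enoate | C/C(=C\CC=[N+]=[N-])C(=O)OC(C)(C)C | intermediate
21 | tert-butyl (E)-4-[(3aS,4R,7aR)-7-(tert-butoxymethyl)-6-iodo-2,2-dimethyl-5-oxo-3a,4,5,7a-tetrahydro-1,3-benzodioxol-4-yl]-2-methylbut-2-enoate | C/C(=C\C[C@H]1C(=O)C(I)=C(COC(C)(C)C)[C@H]2OC(C)(C)O[C@@H]12)C(=O)OC(C)(C)C | intermediate
22 | tert-butyl (E)-4-[(3aS,4R,7aR)-7-(tert-butoxymethyl)-6-[(1E,6R)-6-hydroxyhept-1-en-1-yl]-2,2-dimethyl-5-oxo-3a,4,5,7a-tetrahydro-1,3-benzodioxol-4-yl]-2-methylbut-2-enoate | C/C(=C\C[C@H]1C(=O)C(/C=C/CCC[C@@H](C)O)=C(COC(C)(C)C)[C@H]2OC(C)(C)O[C@@H]12)C(=O)OC(C)(C)C | intermediate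
23 | pestallic acid I | C/C(=C\C[C@H]1C(=O)C(/C=C/CCC[C@@H](C)O)=C(CO)[C@@H](O)[C@H]1O)C(=O)O | target

**Step count:** 10 steps in total.
**Longest linear sequence:** 6 steps (1, 2, 3, 8, 9, 10). The branch from 12 takes 5 steps and the branch from 7 takes 4.

**Steps most likely to fail**

Step 8 (proposed new ring expansion). The risks are epoxide formation, migration of C2, and the wrong C6 epimer. The fallback uses known chemistry, sets out from 19 and comes back at 21.
- BF3·OEt2-promoted insertion of 2-(trimethylsilyl)ethyl diazoacetate into 19 is the established ring enlargement of conjugated cycloalkenones with diazoacetates, in which the saturated α′ carbon migrates. It gives the ring-enlarged 2-(trimethylsilyl)ethyl β-keto ester F1.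
- K2CO3 in acetone with bromide 3 alkylates F1 on the convex face to give the C6-quaternary keto diester F2.
- TBAF buffered with AcOH cleaves the silylethyl ester and the β-keto acid loses CO2. The enol is then protonated on the convex face, which pushes the chain to the dioxolane side and gives 21.

Step 3 (alkylation of lithiated silyldiazomethane with a γ-bromo enoate). The risks are SN2′ or Michael attack and the limited stability of 6. The fallback sets out from 19 and 4, uses 3 later, and comes back at 21.
- Commercial 4 itself is inserted into 19 (BF3·OEt2, CH2Cl2, −78 °C, then mild acid to remove silicon). This gives the C6-unsubstituted iodocyclohexenone acetonide F3.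
- LiHMDS at −78 °C followed by 3 alkylates F3 on the convex face to give the C6 epimer of 21, F4.
- A second deprotonation (LiHMDS, −78 °C) and a quench with a bulky phenol protonates the enolate on the convex face. This inverts C6 and gives 21.

Step 9 (Suzuki coupling on the base-sensitive β-alkoxy ketone). The risks are C6 epimerisation and loss of the C5–O bond. The fallback moves the coupling ahead of the ring expansion, sets out from 11 and 19, and comes back at 23.
- TBSCl and imidazole convert 11 into the silyl-protected boronate F5.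
- F5 couples with the robust cyclopentenone 19 under the step 9 conditions to give the 2-alkenylcyclopentenone F6.
- The step 8 conditions with 6 enlarge F6 to the silyl-protected cyclohexenone F7.
- The step 10 conditions also remove the silyl ether and give 23.

**Further compounds**
F1 | step 8 | 2-(trimethylsilyl)ethyl (3aS,7aR)-7-(tert-butoxymethyl)-6-iodo-2,2-dimethyl-5-oxo-3a,4,5,7a-tetrahydro-1,3-benzodioxole-4-carboxylate (C4 epimers and enol) | C[Si](C)(C)CCOC(=O)C1C(=O)C(I)=C(COC(C)(C)C)[C@H]2OC(C)(C)O[C@@H]12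
F2 | step 8 | 2-(trimethylsilyl)ethyl (3aS,4R,7aR)-4-[(E)-4-tert-butoxy-3-methyl-4-oxobut-2-en-1-yl]-7-(tert-butoxymethyl)-6-iodo-2,2-dimethyl-5-oxo-3a,4,5,7a-tetrahydro-1,3-benzodioxole-4-carboxylate | C/C(=C\C[C@]1(C(=O)OCC[Si](C)(C)C)C(=O)C(I)=C(COC(C)(C)C)[C@H]2OC(C)(C)O[C@@H]12)C(=O)OC(C)(C)C
F3 | step 3 | (3aS,7aR)-7-(tert-butoxymethyl)-6-iodo-2,2-dimethyl-3a,7a-dihydro-1,3-benzodioxol-5(4H)-one | C1C(=O)C(I)=C(COC(C)(C)C)[C@H]2OC(C)(C)O[C@@H]12
F4 | step 3 | tert-butyl (E)-4-[(3aS,4S,7aR)-7-(tert-butoxymethyl)-6-iodo-2,2-dimethyl-5-oxo-3a,4,5,7a-tetrahydro-1,3-benzodioxol-4-yl]-2-methylbut-2-enoate | C/C(=C\C[C@@H]1C(=O)C(I)=C(COC(C)(C)C)[C@H]2OC(C)(C)O[C@@H]12)C(=O)OC(C)(C)C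
F5 | step 9 | tert-butyldimethyl{[(R,E)-7-(4,4,5,5-tetramethyl-1,3,2-dioxaborolan-2-yl)hept-6-en-2-yl]oxy}silane | C[C@@H](O[Si](C)(C)C(C)(C)C)CCC/C=C/B1OC(C)(C)C(C)(C)O1
F6 | step 9 | (3aR,6aR)-6-(tert-butoxymethyl)-5-[(1E,6R)-6-(tert-butyldimethylsilyloxy)hept-1-en-1-yl]-2,2-dimethyl-3a,6a-dihydro-4H-cyclopenta[d][1,3]dioxol-4-one | O=C1C(/C=C/CCC[C@@H](C)O[Si](C)(C)C(C)(C)C)=C(COC(C)(C)C)[C@H]2OC(C)(C)O[C@@H]12
F7 | step 9 | tert-butyl (E)-4-[(3aS,4R,7aR)-7-(tert-butoxymethyl)-6-[(1E,6R)-6-(tert-butyldimethylsilyloxy)hept-1-en-1-yl]-2,2-dimethyl-5-oxo-3a,4,5,7a-tetrahydro-1,3-benzodioxol-4-yl]-2-methylbut-2-enoate | C/C(=C\C[C@H]1C(=O)C(/C=C/CCC[C@@H](C)O[Si](C)(C)C(C)(C)C)=C(COC(C)(C)C)[C@H]2OC(C)(C)O[C@@H]12)C(=O)OC(C)(C)C
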